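**Strategy.** The cyclohexane ring is disconnected at C3–C4. The key step exploits the exocyclic tetrasubstituted alkene on ring carbon C3 (methyl cis to C4, oxidised carbon cis to C2) together with carbinol C6 across the ring: the alkene is a former alkyne that has taken up C4 and a methyl group on one face, and C6 is a former ketone whose vinyl group supplies C5 and C4. One nickel-catalysed operation joins C4 to C3, delivers CH3 from zinc, closes the six-membered ring and fixes the alkene geometry. The precursor is an acyclic vinyl ketone carrying C1 and C2 (set by a Claisen rearrangement of a lactone-derived cyclic ketene acetal), a propargylic triethylsilyl ether and a PMB-protected arm.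

Key step: step 12

Remark: atom labels C1–C6 are those of the target ring (C1 quaternary, C2 bearing the three-carbon chain, C3 the alkylidene carbon, C6 the carbinol; as a cyclohexanone, C3 is position 4) and are kept for all intermediates; TBS = tert-butyldimethylsilyl, TES = triethylsilyl, PMB = 4-methoxybenzyl; in step 15 (R)-TRIP is assumed to give the (R)-alcohol by analogy with aryl aldehydes, and its antipode would be used otherwise.

Step 1
Reactants: 1 (2R)-but-3-yn-2-ol; 2 tert-butyl(3-iodopropoxy)dimethylsilane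
Product: 3 (2R)-7-(TBSO)hept-3-yn-2-ol
Conditions: n-BuLi (2.1 equiv), THF, −78 → 0 °C; then 2, DMPU, 0 → 23 °C
Reagents that add atoms: none
Why: C-alkylation of the alkoxide–acetylide dianion (acetylide SN2 on a primary iodide) extends the alkyne without touching the carbinol stereocentre.

Step 2
Reactants: 3
Product: 4 (2R,3E)-7-(TBSO)hept-3-en-2-ol
Conditions: NaAlH2(OCH2CH2OMe)2, THF, 0 → 23 °C
Reagents that add atoms: none
Why: Hydroxyl-directed trans-hydroalumination of a propargylic alcohol gives the (E)-allylic alcohol, the stereocentre being a spectator.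

Step 3
Reactants: 5 3-methyloxolan-2-one (racemic)
Product: 7 2,2-diethoxy-3-methyloxolane, via O-ethyl lactonium tetrafluoroborate 6 (not isolated)
Conditions: Et3O·BF4, CH2Cl2, 23 °C; then NaOEt, EtOH, 0 °C
Reagents that add atoms: triethyloxonium tetrafluoroborate, CC[O+](CC)CC.F[B-](F)(F)F; sodium ethoxide, [Na+].[O-]CC
Why: O-ethylation of the lactone carbonyl and capture of the dialkoxycarbenium ion by ethoxide is the standard preparation of lactone orthoesters, and the α-stereocentre is irrelevant because it becomes sp2 in step 4.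

Step 4
Reactants: 4; 7 (3 equiv)
Product: 10 (3R)-3-[(4S,5E)-1-(TBSO)hept-5-en-4-yl]-3-methyloxolan-2-one, via mixed orthoester 8 (not isolated), via cyclic ketene acetal 9 (not isolated)
Conditions: EtCO2H (5 mol %), xylene, 140 °C, EtOH distilled off
Reagents that add atoms: none
Why: Johnson–Claisen (orthoester) rearrangement in which the ketene acetal C=C lies inside the dihydrofuran ring, so that methyl is necessarily cis to the allyloxy oxygen, and the chair transition state with the carbinol methyl equatorial transfers the (R)-C–O centre to C2, sets quaternary C1 relative to it and leaves an (E)-propenyl group.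

Step 5
Reactants: 10
Product: 12 (2R)-5-(TBSO)-2-[(3R)-3-methyl-2-oxooxolan-3-yl]pentanal, via secondary ozonide 11 (not isolated)
Conditions: O3, CH2Cl2, −78 °C; then PPh3, −78 → 23 °C
Reagents that add atoms: ozone, [O-][O+]=O
Why: Ozonolysis with reductive work-up cleaves the only C=C bond under neutral conditions that leave the lactone, the silyl ether and the α-stereocentre C2 untouched.

Step 6
Reactants: 12
Product: 13 (3R)-3-[(3S)-6-(TBSO)hex-1-yn-3-yl]-3-methyloxolan-2-one
Conditions: MeC(O)C(N2)P(O)(OMe)2, K2CO3, MeOH, 0 → 23 °C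
Reagents that add atoms: dimethyl (1-diazo-2-oxopropyl)phosphonate, CC(=O)C(=[N+]=[N-])P(=O)(OC)OC
Why: Ohira–Bestmann (Seyferth–Gilbert) homologation turns the aldehyde into the terminal alkyne under mild carbonate conditions, C2 being shielded from enolisation by the adjacent quaternary C1.

Step 7
Reactants: 13
Product: 16 (3R)-3-[(4S)-7-(TBSO)-1-(TESO)hept-2-yn-4-yl]-3-methyloxolan-2-one, via lithium acetylide 14 (not isolated), via lithium alkoxide 15 (not isolated)
Conditions: LiN(i-Pr)2, THF, −78 °C; CH2O (gas), −78 → 0 °C; then Et3SiCl, 0 °C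
Reagents that add atoms: formaldehyde, C=O; chlorotriethylsilane, CC[Si](Cl)(CC)CC
Why: Acetylide addition to monomeric formaldehyde and O-silylation of the resulting alkoxide in one flask; the lactone has no α-hydrogen and a neopentyl-shielded carbonyl, so it should not compete at −78 °C.

Step 8
Reactants: 16
Product: 17 (3R)-3-[(4S)-7-(TBSO)-1-(TESO)hept-2-yn-4-yl]-3-methyloxolan-2-ol (both anomers)
Conditions: i-Bu2AlH (1.2 equiv), CH2Cl2, −78 °C
Reagents that add atoms: none
Why: Partial hydride reduction of a lactone stops at the aluminium lactolate at −78 °C and gives the lactol on work-up.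

Step 9
Reactants: 17; 18 vinylmagnesium bromide (3 equiv)
Product: 19 (4R,5S)-8-(TBSO)-4-(2-hydroxyethyl)-4-methyl-5-[3-(TESO)prop-1-yn-1-yl]oct-1-en-3-ol (both C3 epimers)
Conditions: THF, 0 → 23 °C
Reagents that add atoms: none
Why: Grignard 1,2-addition to the open hydroxy-aldehyde form of the lactol; the new carbinol centre need not be controlled because it is oxidised in step 11.

Step 10
Reactants: 19
Product: 20 (4R,5S)-8-(TBSO)-4-[2-(PMBO)ethyl]-4-methyl-5-[3-(TESO)prop-1-yn-1-yl]oct-1-en-3-ol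
Conditions: NaH (1.05 equiv), PMBCl, Bu4NI (cat.), THF–DMF, 0 °C
Reagents that add atoms: 4-methoxybenzyl chloride, COc1ccc(CCl)cc1
Why: Williamson etherification with one equivalent of base selects the primary alkoxide, the secondary alcohol beside quaternary C1 being too hindered to be alkylated.

Step 11
Reactants: 20
Product: 21 (4R,5S)-8-(TBSO)-4-[2-(PMBO)ethyl]-4-methyl-5-[3-(TESO)prop-1-yn-1-yl]oct-1-en-3-one
Conditions: DMP, NaHCO3, CH2Cl2, 0 → 23 °C
Reagents that add atoms: none
Why: Dess–Martin oxidation of the secondary allylic alcohol under buffered, non-nucleophilic conditions gives the polymerisation-prone vinyl ketone, which is taken on at once.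

Step 12
Reactants: 21
Product: 23 (2R,3S,4Z)-3-[3-(TBSO)propyl]-2-[2-(PMBO)ethyl]-2-methyl-4-[1-(TESO)propan-2-ylidene]cyclohexan-1-one, via trimethylsilyl enol ether 22 (not isolated)
Conditions: Ni(cod)2 (10 mol %), Me2Zn (3 equiv), Me3SiCl (3 equiv), THF, 0 °C, slow addition of 21; then K2CO3, MeOH, 0 °C
Reagents that add atoms: dimethylzinc, C[Zn]C
Why: Proposed new method: zerovalent nickel, assisted by Me3SiCl as oxygen acceptor, should add oxidatively to the s-trans vinyl ketone to give a 1-silyloxyallyl nickel species bound at C4; the C3≡C triple bond then inserts into the Ni–C4 bond by syn carbonickelation, Me2Zn transfers methyl to nickel, and C–CH3 reductive elimination with retention releases silyl enol ether 22 and the catalyst. The closest known reaction types are the nickel-catalysed alkylative cyclization of alkynyl enones tethered through the β-carbon with organozincs (five-membered rings by way of a chelated oxanickelacycle) and the intermolecular nickel-catalysed coupling of vinyl ketones, alkynes, Me2Zn and Me3SiCl; here the tether ends at the carbonyl carbon, so C6 becomes a ring atom and its oxygen lies trans to C4 in the ring enolate and cannot chelate nickel, which is why the silyl chloride is added and why the step is untested for this substrate class. The cyclohexanone ring closes in the 6-exo-dig mode with respect to the alkyne (endo with respect to the enone C=C). No stereocentre is formed: C1 and C2 are carried over unchanged, and the alkene geometry (CH3 cis to C4, CH2OSiEt3 cis to C2) follows from syn addition across the alkyne and retentive reductive elimination. The step needs alkyne insertion to outrun direct 1,4-transfer of methyl and exo to beat endo insertion; the alkyne held three atoms from the carbonyl carbon by quaternary C1 and the unhindered terminal C4 should secure both.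

Step 13
Reactants: 23
Product: 24 (2R,3S,4Z)-3-[3-(TBSO)propyl]-2-(2-hydroxyethyl)-2-methyl-4-[1-(TESO)propan-2-ylidene]cyclohexan-1-one
Conditions: DDQ, CH2Cl2–pH 7 buffer, 0 °C
Reagents that add atoms: none
Why: Oxidative PMB ether cleavage by DDQ (benzylic hydride abstraction and hydrolysis) does not touch silyl ethers, the ketone or the tetrasubstituted alkene.

Step 14
Reactants: 24
Product: 25 (2R,3S,4Z)-3-[3-(TBSO)propyl]-2-(2-iodoethyl)-2-methyl-4-[1-(TESO)propan-2-ylidene]cyclohexan-1-one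
Conditions: I2, PPh3, imidazole, CH2Cl2, 0 °C
Reagents that add atoms: iodine, II
Why: Appel-type iodination converts the primary alcohol into the iodide by SN2 displacement of the oxyphosphonium group under imidazole-buffered conditions that spare the triethylsilyl ether.

Step 15
Reactants: 26 3-methylbut-2-enal; 27 4,4,5,5-tetramethyl-2-(propa-1,2-dien-1-yl)-1,3,2-dioxaborolane
Product: 28 (4R)-6-methylhept-5-en-1-yn-4-ol
Conditions: (R)-TRIP phosphoric acid (5 mol %), 4 Å molecular sieves, toluene, −20 °C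
Reagents that add atoms: none
Why: Chiral phosphoric acid-catalysed propargylation of an aldehyde by an allenylboronate through a closed six-membered SE2' transition state, in which the catalyst selects the aldehyde face and so sets the (R)-carbinol.

Step 16
Reactants: 28
Product: 30 (1E,4R)-1-iodo-2,6-dimethylhepta-1,5-dien-4-ol, via alkenylalane 29 (not isolated)
Conditions: Me3Al (3 equiv), Cp2ZrCl2 (0.25 equiv), CH2Cl2, 0 → 23 °C; then I2, THF, −30 °C
Reagents that add atoms: trimethylaluminium, C[Al](C)C; iodine, II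
Why: Zirconium-catalysed methylalumination of the terminal alkyne (syn addition, methyl to the inner carbon) and iodinolysis of the C–Al bond with retention give the (E)-iodoalkene, the alcohol travelling as its aluminium alkoxide.

Step 17
Reactants: 30
Product: 31 tert-butyl{[(1E,4R)-1-iodo-2,6-dimethylhepta-1,5-dien-4-yl]oxy}dimethylsilane
Conditions: TBSCl, imidazole, DMF, 23 °C
Reagents that add atoms: tert-butyldimethylsilyl chloride, CC(C)(C)[Si](C)(C)Cl
Why: Standard silylation of a secondary alcohol, needed so that this oxygen stays masked during the later allylic oxidation.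

Step 18
Reactants: 31; 32 (4-bromobut-1-yn-1-yl)trimethylsilane
Product: 34 tert-butyl{[(5E,8R)-6,10-dimethyl-1-(trimethylsilyl)undeca-5,9-dien-1-yn-8-yl]oxy}dimethylsilane, via alkylzinc bromide 33 (not isolated)
Conditions: 32, Zn dust, I2 (5 mol %), DMA, 70 °C; then 31, PdCl2(dppf) (3 mol %), THF, 50 °C
Reagents that add atoms: none
Why: Negishi coupling of a homopropargylic alkylzinc bromide with the alkenyl iodide proceeds with retention of the (E)-geometry, the C-silyl group keeping the alkyne terminus inert.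

Step 19
Reactants: 34
Product: 35 tert-butyl{[(5E,8R)-6,10-dimethylundeca-5,9-dien-1-yn-8-yl]oxy}dimethylsilane
Conditions: K2CO3, MeOH, 23 °C
Reagents that add atoms: none
Why: Methanolysis of the alkynyl C–Si bond under carbonate catalysis leaves the TBS ether intact.

Step 20
Reactants: 35
Product: 37 tert-butyl{[(1E,5E,8R)-1-iodo-2,6,10-trimethylundeca-1,5,9-trien-8-yl]oxy}dimethylsilane, via alkenylalane 36 (not isolated)
Conditions: Me3Al (2 equiv), Cp2ZrCl2 (0.2 equiv), H2O (1 equiv), CH2Cl2, −23 °C; then I2, THF, −23 °C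
Reagents that add atoms: trimethylaluminium, C[Al](C)C; iodine, II
Why: A second zirconium-catalysed syn-methylalumination and iodinolysis, run in the water-accelerated mode at low temperature to spare the allylic silyl ether, gives the (E)-alkenyl iodide.

Step 21
Reactants: 25; 37
Product: 39 (2R,3S,4Z)-3-[3-(TBSO)propyl]-2-[(3E,7E,10R)-10-(TBSO)-4,8,12-trimethyltrideca-3,7,11-trien-1-yl]-2-methyl-4-[1-(TESO)propan-2-ylidene]cyclohexan-1-one, via alkylzinc iodide 38 (not isolated)
Conditions: 25, Zn dust, LiCl, THF, 35 °C; then 37, Pd(OAc)2 (2 mol %), SPhos (4 mol %), THF, 23 °C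
Reagents that add atoms: none
Why: Direct zinc insertion into the primary C–I bond tolerates the ketone, and Negishi sp3–sp2 coupling with the alkenyl iodide retains the (E)-geometry; coupling before methyl addition avoids a tertiary alkoxide next to the iodide.

Step 22
Reactants: 39
Product: 40 (1R,2R,3S,4Z)-3-[3-(TBSO)propyl]-2-[(3E,7E,10R)-10-(TBSO)-4,8,12-trimethyltrideca-3,7,11-trien-1-yl]-1,2-dimethyl-4-[1-(TESO)propan-2-ylidene]cyclohexan-1-ol
Conditions: MeMgBr, CeCl3, THF, −78 → −40 °C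
Reagents that add atoms: methylmagnesium bromide, C[Mg]Br
Why: 1,2-Addition of the organocerium reagent (which suppresses enolisation): the C2 chain sits axial to avoid allylic strain with the exocyclic CH2OSiEt3 group and blocks the axial trajectory at C6, so methyl should enter equatorially and leave the hydroxyl axial, cis to the C2 chain and to the C1 methyl as in the target.

Step 23
Reactants: 40
Product: 41 (1R,2R,3S,4Z)-3-[3-(TBSO)propyl]-2-[(3E,7E,10R)-10-(TBSO)-4,8,12-trimethyltrideca-3,7,11-trien-1-yl]-4-(1-hydroxypropan-2-ylidene)-1,2-dimethylcyclohexan-1-ol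
Conditions: PPTS (0.2 equiv), MeOH–CH2Cl2, 0 °C
Reagents that add atoms: none
Why: Acid-catalysed methanolysis distinguishes the primary triethylsilyl ether from the two TBS ethers by rate, so only the allylic oxygen on the ring is unmasked.

Step 24
Reactants: 41
Product: 42 (2Z)-2-[(2S,3R,4R)-2-[3-(TBSO)propyl]-3-[(3E,7E,10R)-10-(TBSO)-4,8,12-trimethyltrideca-3,7,11-trien-1-yl]-4-hydroxy-3,4-dimethylcyclohexylidene]propanal
Conditions: MnO2 (20 equiv), CH2Cl2, 23 °C
Reagents that add atoms: none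
Why: MnO2 oxidises only the free primary allylic alcohol, because the side-chain allylic oxygen is still silylated, and gives the enal without change of alkene geometry.

Step 25
Reactants: 42
Product: 43 (2Z)-2-[(2S,3R,4R)-4-hydroxy-2-(3-hydroxypropyl)-3-[(3E,7E,10R)-10-hydroxy-4,8,12-trimethyltrideca-3,7,11-trien-1-yl]-3,4-dimethylcyclohexylidene]propanal (CNP0270422.1)
Conditions: HF·pyridine, pyridine, THF, 0 → 23 °C
Reagents that add atoms: none
Why: Fluoride-mediated desilylation under pyridine-buffered conditions removes both TBS groups without base-induced isomerisation of the enal or acid-induced ionisation of the allylic alcohol.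

**Compound list**

1 | (2R)-but-3-yn-2-ol | C[C@@H](O)C#C | starting material
2 | tert-butyl(3-iodopropoxy)dimethylsilane | ICCCO[Si](C)(C)C(C)(C)C | starting material
3 | (2R)-7-(TBSO)hept-3-yn-2-ol | C[C@@H](O)C#CCCCO[Si](C)(C)C(C)(C)C | intermediate
4 | (2R,3E)-7-(TBSO)hept-3-en-2-ol | C[C@@H](O)/C=C/CCCO[Si](C)(C)C(C)(C)C | intermediate
5 | 3-methyloxolan-2-one (3-methyldihydrofuran-2(3H)-one, racemic) | CC1CCOC1=O | starting material
6 | 2-ethoxy-3-methyl-4,5-dihydro-3H-furan-1-ium tetrafluoroborate (O-ethyl lactonium salt) | CCOC1=[O+]CCC1C.F[B-](F)(F)F | intermediate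
7 | 2,2-diethoxy-3-methyloxolane | CCOC1(OCC)OCCC1C | intermediate
8 | 2-ethoxy-3-methyl-2-{[(2R,3E)-7-(TBSO)hept-3-en-2-yl]oxy}oxolane (mixed orthoester) | CCOC1(O[C@H](C)/C=C/CCCO[Si](C)(C)C(C)(C)C)OCCC1C | intermediate
9 | 5-{[(2R,3E)-7-(TBSO)hept-3-en-2-yl]oxy}-4-methyl-2,3-dihydrofuran (cyclic ketene acetal) | CC1=C(O[C@H](C)/C=C/CCCO[Si](C)(C)C(C)(C)C)OCC1 | intermediate
10 | (3R)-3-[(4S,5E)-1-(TBSO)hept-5-en-4-yl]-3-methyloxolan-2-one | O1CC[C@](C1=O)(C)[C@@H](CCCO[Si](C)(C)C(C)(C)C)/C=C/C | intermediate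
11 | (3R)-3-[(1R)-4-(TBSO)-1-(5-methyl-1,2,4-trioxolan-3-yl)butyl]-3-methyloxolan-2-one (secondary ozonide) | O1CC[C@](C1=O)(C)[C@@H](CCCO[Si](C)(C)C(C)(C)C)C2OOC(C)O2 | intermediate
12 | (2R)-5-(TBSO)-2-[(3R)-3-methyl-2-oxooxolan-3-yl]pentanal | O1CC[C@](C1=O)(C)[C@@H](CCCO[Si](C)(C)C(C)(C)C)C=O | intermediate
13 | (3R)-3-[(3S)-6-(TBSO)hex-1-yn-3-yl]-3-methyloxolan-2-one | O1CC[C@](C1=O)(C)[C@@H](CCCO[Si](C)(C)C(C)(C)C)C#C | intermediate
14 | lithium acetylide of 13 | O1CC[C@](C1=O)(C)[C@@H](CCCO[Si](C)(C)C(C)(C)C)C#C[Li] | intermediate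
15 | lithium (4S)-7-(TBSO)-4-[(3R)-3-methyl-2-oxooxolan-3-yl]hept-2-yn-1-olate | O1CC[C@](C1=O)(C)[C@@H](CCCO[Si](C)(C)C(C)(C)C)C#CCO[Li] | intermediate
16 | (3R)-3-[(4S)-7-(TBSO)-1-(TESO)hept-2-yn-4-yl]-3-methyloxolan-2-one | O1CC[C@](C1=O)(C)[C@@H](CCCO[Si](C)(C)C(C)(C)C)C#CCO[Si](CC)(CC)CC | intermediate
17 | (3R)-3-[(4S)-7-(TBSO)-1-(TESO)hept-2-yn-4-yl]-3-methyloxolan-2-ol (both anomers) | O1CC[C@](C1O)(C)[C@@H](CCCO[Si](C)(C)C(C)(C)C)C#CCO[Si](CC)(CC)CC | intermediate
18 | vinylmagnesium bromide | C=C[Mg]Br | starting material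
19 | (4R,5S)-8-(TBSO)-4-(2-hydroxyethyl)-4-methyl-5-[3-(TESO)prop-1-yn-1-yl]oct-1-en-3-ol (both C3 epimers) | OCC[C@](C(O)C=C)(C)[C@@H](CCCO[Si](C)(C)C(C)(C)C)C#CCO[Si](CC)(CC)CC | intermediate
20 | (4R,5S)-8-(TBSO)-4-[2-(PMBO)ethyl]-4-methyl-5-[3-(TESO)prop-1-yn-1-yl]oct-1-en-3-ol | COc1ccc(COCC[C@](C(O)C=C)(C)[C@@H](CCCO[Si](C)(C)C(C)(C)C)C#CCO[Si](CC)(CC)CC)cc1 | intermediate
21 | (4R,5S)-8-(TBSO)-4-[2-(PMBO)ethyl]-4-methyl-5-[3-(TESO)prop-1-yn-1-yl]oct-1-en-3-one (ynenone, key-step precursor) | COc1ccc(COCC[C@](C(=O)C=C)(C)[C@@H](CCCO[Si](C)(C)C(C)(C)C)C#CCO[Si](CC)(CC)CC)cc1 | intermediate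
22 | C5=C6 trimethylsilyl enol ether of 23 | COc1ccc(COCC[C@]2(C)[C@@H](CCCO[Si](C)(C)C(C)(C)C)/C(=C(/C)CO[Si](CC)(CC)CC)CC=C2O[Si](C)(C)C)cc1 | intermediate
23 | (2R,3S,4Z)-3-[3-(TBSO)propyl]-2-[2-(PMBO)ethyl]-2-methyl-4-[1-(TESO)propan-2-ylidene]cyclohexan-1-one (key-step product) | COc1ccc(COCC[C@]2(C)[C@@H](CCCO[Si](C)(C)C(C)(C)C)/C(=C(/C)CO[Si](CC)(CC)CC)CCC2=O)cc1 | intermediate
24 | (2R,3S,4Z)-3-[3-(TBSO)propyl]-2-(2-hydroxyethyl)-2-methyl-4-[1-(TESO)propan-2-ylidene]cyclohexan-1-one | OCC[C@]1(C)[C@@H](CCCO[Si](C)(C)C(C)(C)C)/C(=C(/C)CO[Si](CC)(CC)CC)CCC1=O | intermediate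
25 | (2R,3S,4Z)-3-[3-(TBSO)propyl]-2-(2-iodoethyl)-2-methyl-4-[1-(TESO)propan-2-ylidene]cyclohexan-1-one | ICC[C@]1(C)[C@@H](CCCO[Si](C)(C)C(C)(C)C)/C(=C(/C)CO[Si](CC)(CC)CC)CCC1=O | intermediate
26 | 3-methylbut-2-enal | CC(C)=CC=O | starting material
27 | 4,4,5,5-tetramethyl-2-(propa-1,2-dien-1-yl)-1,3,2-dioxaborolane | C=C=CB1OC(C)(C)C(C)(C)O1 | starting material
28 | (4R)-6-methylhept-5-en-1-yn-4-ol | CC(C)=C[C@H](O)CC#C | intermediate
29 | [(1E,4R)-4-(dimethylalumanyloxy)-2,6-dimethylhepta-1,5-dien-1-yl]dimethylalane | CC(C)=C[C@H](O[Al](C)C)C/C(C)=C/[Al](C)C | intermediate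
30 | (1E,4R)-1-iodo-2,6-dimethylhepta-1,5-dien-4-ol | CC(C)=C[C@H](O)C/C(C)=C/I | intermediate
31 | tert-butyl{[(1E,4R)-1-iodo-2,6-dimethylhepta-1,5-dien-4-yl]oxy}dimethylsilane | CC(C)=C[C@H](O[Si](C)(C)C(C)(C)C)C/C(C)=C/I | intermediate
32 | (4-bromobut-1-yn-1-yl)trimethylsilane | C[Si](C)(C)C#CCCBr | starting material
33 | bromo[4-(trimethylsilyl)but-3-yn-1-yl]zinc | C[Si](C)(C)C#CCC[Zn]Br | intermediate
34 | tert-butyl{[(5E,8R)-6,10-dimethyl-1-(trimethylsilyl)undeca-5,9-dien-1-yn-8-yl]oxy}dimethylsilane | CC(C)=C[C@H](O[Si](C)(C)C(C)(C)C)C/C(C)=C/CCC#C[Si](C)(C)C | intermediate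
35 | tert-butyl{[(5E,8R)-6,10-dimethylundeca-5,9-dien-1-yn-8-yl]oxy}dimethylsilane | CC(C)=C[C@H](O[Si](C)(C)C(C)(C)C)C/C(C)=C/CCC#C | intermediate
36 | [(1E,5E,8R)-8-(TBSO)-2,6,10-trimethylundeca-1,5,9-trien-1-yl]dimethylalane | CC(C)=C[C@H](O[Si](C)(C)C(C)(C)C)C/C(C)=C/CC/C(C)=C/[Al](C)C | intermediate
37 | tert-butyl{[(1E,5E,8R)-1-iodo-2,6,10-trimethylundeca-1,5,9-trien-8-yl]oxy}dimethylsilane | CC(C)=C[C@H](O[Si](C)(C)C(C)(C)C)C/C(C)=C/CC/C(C)=C/I | intermediate
38 | alkylzinc iodide of 25 (C–I replaced by C–ZnI) | I[Zn]CC[C@]1(C)[C@@H](CCCO[Si](C)(C)C(C)(C)C)/C(=C(/C)CO[Si](CC)(CC)CC)CCC1=O | intermediate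
39 | (2R,3S,4Z)-3-[3-(TBSO)propyl]-2-[(3E,7E,10R)-10-(TBSO)-4,8,12-trimethyltrideca-3,7,11-trien-1-yl]-2-methyl-4-[1-(TESO)propan-2-ylidene]cyclohexan-1-one | CC(C)=C[C@H](O[Si](C)(C)C(C)(C)C)C/C(C)=C/CC/C(C)=C/CC[C@]1(C)[C@@H](CCCO[Si](C)(C)C(C)(C)C)/C(=C(/C)CO[Si](CC)(CC)CC)CCC1=O | intermediate
40 | (1R,2R,3S,4Z)-3-[3-(TBSO)propyl]-2-[(3E,7E,10R)-10-(TBSO)-4,8,12-trimethyltrideca-3,7,11-trien-1-yl]-1,2-dimethyl-4-[1-(TESO)propan-2-ylidene]cyclohexan-1-ol | CC(C)=C[C@H](O[Si](C)(C)C(C)(C)C)C/C(C)=C/CC/C(C)=C/CC[C@]1(C)[C@@H](CCCO[Si](C)(C)C(C)(C)C)/C(=C(/C)CO[Si](CC)(CC)CC)CC[C@@]1(C)O | intermediate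
41 | (1R,2R,3S,4Z)-3-[3-(TBSO)propyl]-2-[(3E,7E,10R)-10-(TBSO)-4,8,12-trimethyltrideca-3,7,11-trien-1-yl]-4-(1-hydroxypropan-2-ylidene)-1,2-dimethylcyclohexan-1-ol | CC(C)=C[C@H](O[Si](C)(C)C(C)(C)C)C/C(C)=C/CC/C(C)=C/CC[C@]1(C)[C@@H](CCCO[Si](C)(C)C(C)(C)C)/C(=C(/C)CO)CC[C@@]1(C)O | intermediate
42 | (2Z)-2-[(2S,3R,4R)-2-[3-(TBSO)propyl]-3-[(3E,7E,10R)-10-(TBSO)-4,8,12-trimethyltrideca-3,7,11-trien-1-yl]-4-hydroxy-3,4-dimethylcyclohexylidene]propanal | CC(C)=C[C@H](O[Si](C)(C)C(C)(C)C)C/C(C)=C/CC/C(C)=C/CC[C@]1(C)[C@@H](CCCO[Si](C)(C)C(C)(C)C)/C(=C(/C)C=O)CC[C@@]1(C)O | intermediate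
43 | (2Z)-2-[(2S,3R,4R)-4-hydroxy-2-(3-hydroxypropyl)-3-[(3E,7E,10R)-10-hydroxy-4,8,12-trimethyltrideca-3,7,11-trien-1-yl]-3,4-dimethylcyclohexylidene]propanal | CC(C)=C[C@H](O)C/C(C)=C/CC/C(C)=C/CC[C@]1(C)[C@@H](CCCO)/C(=C(/C)C=O)CC[C@@]1(C)O | target

**Step count.** Total: 25 steps. Longest linear sequence: 18 steps (steps 1, 2, 4–14 and 21–25).

**Steps most likely to fail**

Step 12 (ring closure). Alkyne insertion may be outrun by direct 1,4-transfer of methyl to the vinyl ketone, or the alkenylnickel intermediate may lose the silyloxy group by β-elimination. The fallback uses a palladium cascade of known type. It sets out from lactol 17 and returns to ketone 23. Addition of ethynylmagnesium bromide to 17 gives the ethynyl carbinol diol F1, and etherification of its primary hydroxyl (NaH, PMBCl) gives the PMB ether F2. Dess–Martin oxidation gives the terminal ynone F3, and hydroiodination (LiI, AcOH, MeCN; anti addition to the ynone) gives the (Z)-β-iodoenone F4. Pd(PPh3)4 with Me4Sn in DMF at 70 °C should then bring about oxidative addition at C4–I, 6-exo-dig syn carbopalladation of the C3≡C alkyne and Stille transfer of methyl, giving the 4-alkylidenecyclohex-2-enone F5 with CH3 cis to C4. Conjugate reduction of the C4=C5 bond with [(Ph3P)CuH]6 (the fully substituted δ-carbon blocks 1,6-reduction) leads back to 23.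

Step 4 (orthoester Claisen). Formation of the tetrasubstituted cyclic ketene acetal at 140 °C may be slower than ionisation or dehydration of the secondary allylic alcohol, and chair selectivity may erode at that temperature. The fallback is a low-temperature enolate Claisen rearrangement. It sets out from allylic alcohol 4 and returns to lactone 10. Lactone 5 is opened and etherified (KOH, PMBCl, toluene, reflux; then aqueous KOH) to 4-(PMBO)-2-methylbutanoic acid F6, which is esterified with 4 (DCC, DMAP) to the allyl ester F7. Ireland–Claisen rearrangement (KN(SiMe3)2, Me3SiCl, toluene, −78 → 23 °C) through the chair transition state gives the acid F8; the ketene acetal isomer with methyl cis to the allyloxy oxygen leads to the required C1 configuration. DDQ removes the PMB group and the hydroxy acid F9 lactonises to 10. Enolate geometry is not fixed by a ring here, so the C1 epimer from the other ketene acetal isomer would have to be removed by chromatography at the lactone stage.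

Step 22 (methyl addition at C6). Facial selectivity may be poor, because the axial arm on C1 also hinders the equatorial trajectory, and the hindered ketone may enolise. The fallback replaces direct addition by methylene transfer and reduction. It sets out from ketone 39 and returns to alcohol 40. Corey–Chaykovsky reaction with dimethylsulfoxonium methylide (Me3S(O)I, NaH, DMSO), whose reversible addition ends in the equatorial C–C bond, gives the spiro-epoxide F10 with axial oxygen. LiEt3BH opens the epoxide at its CH2 terminus and gives 40.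

**Further compounds**

F1 | step 12 | (4R,5S)-8-(TBSO)-4-(2-hydroxyethyl)-4-methyl-5-[3-(TESO)prop-1-yn-1-yl]oct-1-yn-3-ol | OCC[C@](C(O)C#C)(C)[C@@H](CCCO[Si](C)(C)C(C)(C)C)C#CCO[Si](CC)(CC)CC
F2 | step 12 | (4R,5S)-8-(TBSO)-4-[2-(PMBO)ethyl]-4-methyl-5-[3-(TESO)prop-1-yn-1-yl]oct-1-yn-3-ol | COc1ccc(COCC[C@](C(O)C#C)(C)[C@@H](CCCO[Si](C)(C)C(C)(C)C)C#CCO[Si](CC)(CC)CC)cc1
F3 | step 12 | (4R,5S)-8-(TBSO)-4-[2-(PMBO)ethyl]-4-methyl-5-[3-(TESO)prop-1-yn-1-yl]oct-1-yn-3-one | COc1ccc(COCC[C@](C(=O)C#C)(C)[C@@H](CCCO[Si](C)(C)C(C)(C)C)C#CCO[Si](CC)(CC)CC)cc1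
F4 | step 12 | (1Z,4R,5S)-8-(TBSO)-1-iodo-4-[2-(PMBO)ethyl]-4-methyl-5-[3-(TESO)prop-1-yn-1-yl]oct-1-en-3-one | COc1ccc(COCC[C@](C(=O)/C=C\I)(C)[C@@H](CCCO[Si](C)(C)C(C)(C)C)C#CCO[Si](CC)(CC)CC)cc1
F5 | step 12 | (4Z,5S,6R)-5-[3-(TBSO)propyl]-6-[2-(PMBO)ethyl]-6-methyl-4-[1-(TESO)propan-2-ylidene]cyclohex-2-en-1-one | COc1ccc(COCC[C@]2(C)[C@@H](CCCO[Si](C)(C)C(C)(C)C)/C(=C(/C)CO[Si](CC)(CC)CC)C=CC2=O)cc1
F6 | step 4 | 4-(PMBO)-2-methylbutanoic acid (racemic) | COc1ccc(COCCC(C)C(=O)O)cc1
F7 | step 4 | (2R,3E)-7-(TBSO)hept-3-en-2-yl 4-(PMBO)-2-methylbutanoate | COc1ccc(COCCC(C)C(=O)O[C@H](C)/C=C/CCCO[Si](C)(C)C(C)(C)C)cc1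
F8 | step 4 | (2R,3S,4E)-3-[3-(TBSO)propyl]-2-[2-(PMBO)ethyl]-2-methylhex-4-enoic acid | COc1ccc(COCC[C@](C(=O)O)(C)[C@@H](CCCO[Si](C)(C)C(C)(C)C)/C=C/C)cc1
F9 | step 4 | (2R,3S,4E)-3-[3-(TBSO)propyl]-2-(2-hydroxyethyl)-2-methylhex-4-enoic acid | OCC[C@](C(=O)O)(C)[C@@H](CCCO[Si](C)(C)C(C)(C)C)/C=C/C
F10 | step 22 | spiro-epoxide of 39 at C6 (1-oxaspiro[2.5]octane; oxygen axial and cis to the C2 chain) | CC(C)=C[C@H](O[Si](C)(C)C(C)(C)C)C/C(C)=C/CC/C(C)=C/CC[C@]1(C)[C@@H](CCCO[Si](C)(C)C(C)(C)C)/C(=C(/C)CO[Si](CC)(CC)CC)CC[C@]12CO2
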